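## Retrosynthetic overview (chromone numbering O1–C8a)

1. The C8–Cl / C5–OH pair comes from chloride opening the C8–O bond of a 5,8-oxygen bridge. C8 inverts and C5 is retained. The phenol benzyl ether falls in the same pot.
2. The C6/C7 cis-diol comes from exo-dihydroxylation of a 5,8-epoxy-5,8-dihydrochromone, which places it syn to the bridge. This gives the all-cis 5,6,7-oxygen array.
3. The 5,8-epoxy-5,8-dihydrochromone is made in one flask. Furan and 4-bromobut-3-yn-2-one undergo an enantioselective Diels–Alder reaction, followed by Claisen acylation with the arylpropanoyl chloride and O-vinylation with loss of bromide.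
4. Ring order: the carbocycle with its oxa-bridge forms first and the γ-pyrone second, in the same flask. The bridge is opened last.
5. The acid chloride comes from O-benzylisovanillin and Meldrum's acid. The bromoynone comes from but-3-yn-2-one.

Assumption: the (S)-prolinol-derived catalyst is taken to give (1R,4S)-10. The sense of induction must be checked on 12, and the equally available (R)-catalyst is used if it is opposite.

## Route

Step 1
Reactants: 1 but-3-yn-2-one
Product: 2 4-bromobut-3-yn-2-one
Conditions: NBS (1.1 equiv), AgNO3 (10 mol %), acetone, rt, 2 h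
Reagents that add atoms: N-bromosuccinimide O=C1CCC(=O)N1Br
Why: This is a silver-catalysed electrophilic bromination of a terminal alkyne (silver acetylide plus NBS), which leaves the ketone untouched and creates no stereocentre.

Step 2
Reactants: 3 3-(benzyloxy)-4-methoxybenzaldehyde; 4 Meldrum's acid (2,2-dimethyl-1,3-dioxane-4,6-dione)
Product: 7 3-[3-(benzyloxy)-4-methoxyphenyl]propanoic acid, via arylidene Meldrum's acid 5 (not isolated), via benzyl Meldrum's acid 6 (not isolated)
Conditions: HCO2H/Et3N (5:2), 95 °C, 4 h; then 2 M HCl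
Reagents that add atoms: none
Why: This is a domino Knoevenagel condensation, formate conjugate (transfer) reduction and hydrolysis–decarboxylation in triethylammonium formate; the benzyl ether survives because no hydrogenation metal is present.

Step 3
Reactants: 7 3-[3-(benzyloxy)-4-methoxyphenyl]propanoic acid
Product: 8 3-[3-(benzyloxy)-4-methoxyphenyl]propanoyl chloride
Conditions: (COCl)2 (1.2 equiv), cat. DMF, CH2Cl2, 0 °C → rt; concentrate, use crude
Reagents that add atoms: oxalyl chloride O=C(Cl)C(=O)Cl
Why: This is a Vilsmeier-type acid chloride formation, to which both aryl ethers are inert.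

Step 4 (key step)
Reactants: 2 4-bromobut-3-yn-2-one; 9 furan; 8 3-[3-(benzyloxy)-4-methoxyphenyl]propanoyl chloride
Product: 12 (5R,8S)-2-{2-[3-(benzyloxy)-4-methoxyphenyl]ethyl}-5,8-dihydro-5,8-epoxy-4H-chromen-4-one, via bromo-oxanorbornadienyl methyl ketone 10 (not isolated), via bromoenone 1,3-diketone 11 (not isolated)
Conditions: (a) 9 (10 equiv), (S)-diphenylprolinol o-tolyl-oxazaborolidine·HNTf2 (20 mol %), toluene, −78 → −40 °C; (b) same flask, LiHMDS (2.5 equiv), THF, −78 °C; (c) 8 (1.05 equiv), −78 °C → rt
Reagents that add atoms: none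
Why: Proposed new method: the boron-bound, LUMO-lowered bromoynone undergoes a concerted [4+2] with furan at a temperature where the thermal background is nil, with one π-face screened by the catalyst aryl group and the furan oxygen turned away from the complexed carbonyl, which fixes both bridgeheads (1R,4S, the later C5 and C8) in one event; without work-up the acetyl group of 10 is enolised and C-acylated by 8 (LiHMDS/acid chloride Claisen-type diketone synthesis), and the diketonate oxygen of 11 closes the γ-pyrone by conjugate addition–bromide elimination at the strained β-bromoenone carbon (C-attack would need a four-membered ring), while the bridgehead C–H bonds cannot enolise and so cannot scramble; the closest known reaction types are the thermal Diels–Alder reaction of furans with 3-bromopropiolates, oxazaborolidinium-catalysed enantioselective Diels–Alder reactions of furan with acrylates and of haloalkynals with cyclopentadiene, and chromone synthesis from 2-haloaryl 1,3-diketones by intramolecular O-arylation.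

Step 5
Reactants: 12 (5R,8S)-2-{2-[3-(benzyloxy)-4-methoxyphenyl]ethyl}-5,8-dihydro-5,8-epoxy-4H-chromen-4-one
Product: 13 (5S,6R,7S,8S)-2-{2-[3-(benzyloxy)-4-methoxyphenyl]ethyl}-6,7-dihydroxy-5,6,7,8-tetrahydro-5,8-epoxy-4H-chromen-4-one (exo-cis-diol syn to the O-bridge)
Conditions: K2OsO4·2H2O (2 mol %), NMO (1.5 equiv), acetone/H2O 4:1, rt
Reagents that add atoms: osmium tetroxide (catalytic oxygen carrier) O=[Os](=O)(=O)=O; N-methylmorpholine N-oxide C[N+]1([O-])CCOCC1; water O
Why: In this Upjohn dihydroxylation osmium adds suprafacially to the only strained, non-conjugated alkene (C6=C7) from the open exo face, so both new C–O bonds are cis to the bridge oxygen at C5 and C8, while the pyrone C=C bonds are electron-poor and inert.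

Step 6
Reactants: 13 (5S,6R,7S,8S)-bridged diol
Product: 14 (5S,6S,7S,8R)-8-chloro-5,6,7-trihydroxy-2-[2-(3-hydroxy-4-methoxyphenyl)ethyl]-5,6,7,8-tetrahydro-4H-chromen-4-one
Conditions: BCl3 (5 equiv), C6HMe5 (3 equiv), CH2Cl2, −78 → −20 °C; MeOH quench, evaporate, pH 7 buffer
Reagents that add atoms: boron trichloride ClB(Cl)Cl
Why: Boron binds the very basic pyrone carbonyl and chelates the peri C5–O bridge oxygen, so chloride attacks the C8–O carbon (attached to C2 of a pyrylium-like ring, hence SN2-activated and SN1-deactivated, and less hindered than C5) from the face opposite the bridge, giving 8R-Cl trans to 7-OH while C5–O is retained as a six-membered boron chelate; this follows the boron-trihalide cleavage of 7-oxanorbornanes to trans-4-halocyclohexanols, the same reagent removes the benzyl ether (BCl3/pentamethylbenzene debenzylation), and the C6 descriptor changes R→S by priority only.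

## Compound list

1 | but-3-yn-2-one | CC(=O)C#C | starting material
2 | 4-bromobut-3-yn-2-one | CC(=O)C#CBr | intermediate
3 | 3-(benzyloxy)-4-methoxybenzaldehyde | COc1ccc(C=O)cc1OCc1ccccc1 | starting material
4 | Meldrum's acid | CC1(C)OC(=O)CC(=O)O1 | starting material
5 | 5-[3-(benzyloxy)-4-methoxybenzylidene]-2,2-dimethyl-1,3-dioxane-4,6-dione | COc1ccc(C=C2C(=O)OC(C)(C)OC2=O)cc1OCc1ccccc1 | intermediate
6 | 5-[3-(benzyloxy)-4-methoxybenzyl]-2,2-dimethyl-1,3-dioxane-4,6-dione | COc1ccc(CC2C(=O)OC(C)(C)OC2=O)cc1OCc1ccccc1 | intermediate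
7 | 3-[3-(benzyloxy)-4-methoxyphenyl]propanoic acid | COc1ccc(CCC(=O)O)cc1OCc1ccccc1 | intermediate
8 | 3-[3-(benzyloxy)-4-methoxyphenyl]propanoyl chloride | COc1ccc(CCC(=O)Cl)cc1OCc1ccccc1 | intermediate
9 | furan | c1ccoc1 | starting material
10 | 1-[(1R,4S)-3-bromo-7-oxabicyclo[2.2.1]hepta-2,5-dien-2-yl]ethan-1-one | CC(=O)C1=C(Br)[C@@H]2C=C[C@H]1O2 | intermediate
11 | 5-[3-(benzyloxy)-4-methoxyphenyl]-1-[(1R,4S)-3-bromo-7-oxabicyclo[2.2.1]hepta-2,5-dien-2-yl]pentane-1,3-dione | COc1ccc(CCC(=O)CC(=O)C2=C(Br)[C@@H]3C=C[C@H]2O3)cc1OCc1ccccc1 | intermediate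
12 | (5R,8S)-2-{2-[3-(benzyloxy)-4-methoxyphenyl]ethyl}-5,8-dihydro-5,8-epoxy-4H-chromen-4-one | COc1ccc(CCc2cc(=O)c3c(o2)[C@@H]4C=C[C@H]3O4)cc1OCc1ccccc1 | intermediate
13 | (5S,6R,7S,8S)-2-{2-[3-(benzyloxy)-4-methoxyphenyl]ethyl}-6,7-dihydroxy-5,6,7,8-tetrahydro-5,8-epoxy-4H-chromen-4-one | COc1ccc(CCc2cc(=O)c3c(o2)[C@@H]4[C@@H](O)[C@@H](O)[C@H]3O4)cc1OCc1ccccc1 | intermediate
14 | (5S,6S,7S,8R)-8-chloro-5,6,7-trihydroxy-2-[2-(3-hydroxy-4-methoxyphenyl)ethyl]-5,6,7,8-tetrahydro-4H-chromen-4-one | COc1ccc(CCc2cc(=O)c3c(o2)[C@H](Cl)[C@@H](O)[C@@H](O)[C@H]3O)cc1O | target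

## Step count and risks

Total steps: 6. Longest linear sequence: 5 (steps 2, 3, 4, 5, 6).

**Step 4.** The risks are low ee, Friedel–Crafts alkylation of furan, and Lewis-acid isomerisation of 10 to a phenol. A moderate ee can be raised by recrystallising 12 or 13. The fallback gives up asymmetric catalysis for a racemic synthesis with resolution. It sets out from 2 and 9. An uncatalysed cycloaddition in neat furan at 35–40 °C gives the racemic bromo ketone F1, which is isolated. F1 is annulated separately with 8 (LiHMDS, THF, −78 °C → rt) to the racemic epoxy-dihydrochromone F2. F2 is resolved by preparative chiral SFC on an amylose phase, and the unwanted (5S,8R)-enantiomer F3 is discarded. The route is rejoined at 12.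

**Step 6.** The risks are attack at C5 instead of C8, partial SN1 leakage to the cis-chloride, aromatisation, and a sluggish bridge. The fallback brings chloride in on an epoxide rather than on the bridge. It sets out from 13. Silyl-halide cleavage (TMSBr, CH2Cl2, −40 → 0 °C, then MeOH) gives the 8-bromo-5,6,7-triol F4. Only its trans-bromohydrin can close with K2CO3/MeOH at 0 °C to the 7,8-epoxide F5, whose epoxide oxygen is syn to the 5,6-diol, so no Payne shift is possible. BCl3/C6HMe5 at −78 °C then opens the epoxide at the allylic C8 with inversion and removes the benzyl group. The route is rejoined at 14.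

**Step 5.** The risks are over-oxidation or osmate retention by the polar tricycle. The fallback oxidises before the pyrone exists. It sets out from 10, which is now isolated after stage (a). OsO4/NMO gives the exo-diol bromo ketone F6. 2,2-Dimethoxypropane/PPTS gives the acetonide F7. LiHMDS/8 annulation gives the acetonide-protected tricycle F8. 80 % AcOH at 40 °C removes the ketal, and the route is rejoined at 13.

## Further compounds

F1 | step 4 | rac-1-(3-bromo-7-oxabicyclo[2.2.1]hepta-2,5-dien-2-yl)ethan-1-one (racemate; bridge fixes the relative configuration) | CC(=O)C1=C(Br)C2C=CC1O2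
F2 | step 4 | rac-2-{2-[3-(benzyloxy)-4-methoxyphenyl]ethyl}-5,8-dihydro-5,8-epoxy-4H-chromen-4-one (racemate) | COc1ccc(CCc2cc(=O)c3c(o2)C4C=CC3O4)cc1OCc1ccccc1
F3 | step 4 | (5S,8R)-2-{2-[3-(benzyloxy)-4-methoxyphenyl]ethyl}-5,8-dihydro-5,8-epoxy-4H-chromen-4-one | COc1ccc(CCc2cc(=O)c3c(o2)[C@H]4C=C[C@@H]3O4)cc1OCc1ccccc1
F4 | step 6 | (5S,6S,7S,8R)-2-{2-[3-(benzyloxy)-4-methoxyphenyl]ethyl}-8-bromo-5,6,7-trihydroxy-5,6,7,8-tetrahydro-4H-chromen-4-one | COc1ccc(CCc2cc(=O)c3c(o2)[C@H](Br)[C@@H](O)[C@@H](O)[C@H]3O)cc1OCc1ccccc1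
F5 | step 6 | 2-{2-[3-(benzyloxy)-4-methoxyphenyl]ethyl}-7,8-epoxy-5,6-dihydroxy-5,6,7,8-tetrahydro-4H-chromen-4-one, epoxide oxygen and both OH on the same face | COc1ccc(CCc2cc(=O)c3c(o2)[C@@H]4[C@@H](O4)[C@@H](O)[C@H]3O)cc1OCc1ccccc1
F6 | step 5 | 1-(3-bromo-5,6-exo-dihydroxy-7-oxabicyclo[2.2.1]hept-2-en-2-yl)ethan-1-one, bridgeheads as in 10 | CC(=O)C1=C(Br)[C@@H]2[C@@H](O)[C@@H](O)[C@H]1O2
F7 | step 5 | 5,6-O-isopropylidene derivative of F6 | CC(=O)C1=C(Br)[C@@H]2[C@@H](OC3(C)C)[C@@H](O3)[C@H]1O2
F8 | step 5 | 6,7-O-isopropylidene derivative of 13 | COc1ccc(CCc2cc(=O)c3c(o2)[C@@H]4[C@@H](OC5(C)C)[C@@H](O5)[C@H]3O4)cc1OCc1ccccc1
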